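**Retrosynthetic overview**
- The target comes from its tetra-O-methyl ether by cleaving the four aryl methyl ethers last.
- The lactone ring (the only ring that is built) and the ring bond between the aryl-bearing carbon and the benzylidene-bearing carbon are formed in one photochemical step: a benzylic C–H bond adds across a tethered arylpropiolate (5-exo-dig). This step also sets the aryl-bearing stereocenter trans to the ester-bearing one and sets the E alkene.
- The cyclisation substrate is the ester of methyl (S)-3-(3,4-dimethoxyphenyl)lactate with 3-(3,4-dimethoxyphenyl)propiolic acid.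
- The lactate comes from methyl (S)-glycidate (the only source of chirality) and an aryl Grignard reagent; the propiolic acid comes from the arylacetylene and CO2.

Assumption: 4-ethynyl-1,2-dimethoxybenzene, 4-bromo-1,2-dimethoxybenzene and methyl (2S)-oxirane-2-carboxylate are bought. Ring positions below use oxolane numbering (O1, C2 bears CO2Me, C3 bears the aryl group, C4 bears the benzylidene group, C5 is the lactone carbonyl).

**Step 1**
Reactants: 1 4-ethynyl-1,2-dimethoxybenzene
Product: 3 3-(3,4-dimethoxyphenyl)prop-2-ynoic acid, via lithium acetylide 2 (not isolated)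
Conditions: n-BuLi (1.05 equiv), THF, −78 °C; CO2, −78 °C → rt; 1 M HCl
Reagents that add atoms: carbon dioxide, O=C=O
Why: The terminal alkyne is deprotonated cleanly by n-BuLi and the lithium acetylide adds to CO2 (carboxylation of an organolithium); no stereocenter is involved.

**Step 2**
Reactants: 4 4-bromo-1,2-dimethoxybenzene; 5 methyl (2S)-oxirane-2-carboxylate
Product: 7 methyl (2S)-3-(3,4-dimethoxyphenyl)-2-hydroxypropanoate, via arylmagnesium bromide 6 (not isolated)
Conditions: Mg, THF, 40 °C; then added slowly (1.2 equiv) to 5, CuI (10 mol%), THF, −40 → −20 °C; 0.5 M HCl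
Reagents that add atoms: none
Why: Copper-catalysed SN2 opening of a glycidic ester by an aryl Grignard reagent occurs at the unsubstituted C3 faster than addition to the ester at −40 °C, and since no bond to C2 is broken the (S) centre of 5 is carried unchanged into 7.

**Step 3**
Reactants: 3 3-(3,4-dimethoxyphenyl)prop-2-ynoic acid; 7 methyl (2S)-3-(3,4-dimethoxyphenyl)-2-hydroxypropanoate
Product: 9 methyl (2S)-3-(3,4-dimethoxyphenyl)-2-{[3-(3,4-dimethoxyphenyl)prop-2-ynoyl]oxy}propanoate, via O-acylisourea 8 (not isolated)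
Conditions: DCC (1.1 equiv), DMAP (5 mol%), CH2Cl2, 0 °C → rt
Reagents that add atoms: none
Why: Steglich esterification acylates the hydroxyl oxygen without touching the C–O bond at the stereocenter, and low DMAP loading at 0 °C keeps the α-acyloxy ester from epimerising and the ynoate from taking up nucleophiles.

**Step 4**
Reactants: 9 methyl (2S)-3-(3,4-dimethoxyphenyl)-2-{[3-(3,4-dimethoxyphenyl)prop-2-ynoyl]oxy}propanoate
Product: 12 methyl (2S,3S,4E)-3-(3,4-dimethoxyphenyl)-4-[(3,4-dimethoxyphenyl)methylidene]-5-oxooxolane-2-carboxylate, via benzylic radical 10 (not isolated), via vinyl radical 11 (not isolated)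
Conditions: (n-Bu4N)4[W10O32] (5 mol%), MeCN (0.02 M), 390 nm LEDs, 40 °C, Ar, stopped at about 80% conversion
Reagents that add atoms: none
Why: Proposed new method: a decatungstate-photocatalysed intramolecular benzylic C–H addition across a tethered arylpropiolate (redox-neutral 5-exo-dig cycloisomerisation), in which the excited [W10O32]4− anion abstracts the electron-rich benzylic hydrogen of 9 (the C2–H is flanked by two acceptor groups and is polarity-mismatched, and the OCH3 hydrogens are stronger), radical 10 attacks the alkyne carbon next to the carbonyl, the position radicals are known to choose on arylpropiolates because a linear aryl-stabilised vinyl radical results, closing the lactone through the s-cis ester rotamer that polar MeCN populates, and vinyl radical 11 takes the hydrogen atom back from the reduced decatungstate; C3 is set trans to the C2 ester because the aryl group on the radical carbon lies anti to the neighbouring CO2Me in the ring-closing transition state, and hydrogen is delivered to 11 from the carbonyl side, away from the C3 aryl group, which gives the E alkene; the closest known reaction types are the intermolecular decatungstate benzylic C–H Giese alkylation of electron-poor alkenes, radical α-addition/cyclisation cascades of aryl alkynoates, and the ester-tethered 5-exo radical closure of polar radical crossover cycloadditions that give γ-butyrolactones.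

**Step 5**
Reactants: 12 methyl (2S,3S,4E)-3-(3,4-dimethoxyphenyl)-4-[(3,4-dimethoxyphenyl)methylidene]-5-oxooxolane-2-carboxylate
Product: 14 methyl (2S,3S,4E)-3-(3,4-dihydroxyphenyl)-4-[(3,4-dihydroxyphenyl)methylidene]-5-oxooxolane-2-carboxylate, via bis(bromobenzodioxaborole) 13 (not isolated)
Conditions: BBr3 (8 equiv), CH2Cl2, −78 → 0 °C; ice water
Reagents that add atoms: none
Why: BBr3 cleaves aryl methyl ethers (Lewis acid complexation, then SN2 attack of bromide on the O-methyl group) much faster than a methyl ester or a γ-lactone below 0 °C, no bond to a stereocenter is touched, and the acidic medium avoids base-induced epimerisation at C3 or migration of the exocyclic alkene.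

**Compound list**
1 | 4-ethynyl-1,2-dimethoxybenzene | COc1ccc(C#C)cc1OC | starting material
2 | lithium (3,4-dimethoxyphenyl)acetylide | COc1ccc(C#C[Li])cc1OC | intermediate
3 | 3-(3,4-dimethoxyphenyl)prop-2-ynoic acid | COc1ccc(C#CC(=O)O)cc1OC | intermediate
4 | 4-bromo-1,2-dimethoxybenzene | COc1ccc(Br)cc1OC | starting material
5 | methyl (2S)-oxirane-2-carboxylate (methyl (S)-glycidate) | COC(=O)[C@@H]1CO1 | starting material
6 | (3,4-dimethoxyphenyl)magnesium bromide | COc1ccc([Mg]Br)cc1OC | intermediate
7 | methyl (2S)-3-(3,4-dimethoxyphenyl)-2-hydroxypropanoate | COC(=O)[C@@H](O)Cc1ccc(OC)c(OC)c1 | intermediate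
8 | O-acylisourea from 3 and DCC | COc1ccc(C#CC(=O)OC(=NC2CCCCC2)NC2CCCCC2)cc1OC | intermediate
9 | methyl (2S)-3-(3,4-dimethoxyphenyl)-2-{[3-(3,4-dimethoxyphenyl)prop-2-ynoyl]oxy}propanoate | COC(=O)[C@@H](OC(=O)C#Cc1ccc(OC)c(OC)c1)Cc1ccc(OC)c(OC)c1 | intermediate
10 | benzylic radical of 9 (radical at C3 of the propanoate) | COC(=O)[C@@H](OC(=O)C#Cc1ccc(OC)c(OC)c1)[CH]c1ccc(OC)c(OC)c1 | intermediate
11 | ring-closed α-aryl vinyl radical ((2S,3S)-lactone, radical on the exocyclic carbon) | COC(=O)[C@H]1OC(=O)C(=[C]c2ccc(OC)c(OC)c2)[C@@H]1c1ccc(OC)c(OC)c1 | intermediate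
12 | methyl (2S,3S,4E)-3-(3,4-dimethoxyphenyl)-4-[(3,4-dimethoxyphenyl)methylidene]-5-oxooxolane-2-carboxylate | COC(=O)[C@H]1OC(=O)/C(=C/c2ccc(OC)c(OC)c2)[C@@H]1c1ccc(OC)c(OC)c1 | intermediate
13 | bis(2-bromo-1,3,2-benzodioxaborole) derivative of 14 (both catechols bound to boron) | COC(=O)[C@H]1OC(=O)/C(=C/c2ccc3OB(Br)Oc3c2)[C@@H]1c1ccc2OB(Br)Oc2c1 | intermediate
14 | methyl (2S,3S,4E)-3-(3,4-dihydroxyphenyl)-4-[(3,4-dihydroxyphenyl)methylidene]-5-oxooxolane-2-carboxylate | COC(=O)[C@H]1OC(=O)/C(=C/c2ccc(O)c(O)c2)[C@@H]1c1ccc(O)c(O)c1 | target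

**Step count and risks**
Total steps: 5. Longest linear sequence: 4 steps (4 and 5 → 7 → 9 → 12 → 14).

Most likely to fail, first: step 4 (the proposed photocyclisation). Ring closure through the ester tether may be slow because the ester must reach its s-cis rotamer, so oligomerisation can compete. Compound 12 carries a weak benzylic and allylic C3–H that the photocatalyst can attack at high conversion. Trans/cis or E/Z mixtures may need chromatography. The fallback uses known chemistry, sets out from Grignard reagent 6 and comes back to the route at 12. Purchased (5S)-5-(hydroxymethyl)furan-2(5H)-one is silylated (t-BuPh2SiCl, imidazole, CH2Cl2) to (5S)-5-({[tert-butyl(diphenyl)silyl]oxy}methyl)furan-2(5H)-one F2. The cuprate from 6 and CuBr·SMe2 (THF, −78 °C) adds anti to the C5 substituent to give the trans lactone (4R,5S)-5-({[tert-butyl(diphenyl)silyl]oxy}methyl)-4-(3,4-dimethoxyphenyl)oxolan-2-one F3. LiN(SiMe3)2 (THF, −78 °C) and then 3,4-dimethoxybenzaldehyde give the aldol adduct (4R,5S)-5-({[tert-butyl(diphenyl)silyl]oxy}methyl)-4-(3,4-dimethoxyphenyl)-3-[(3,4-dimethoxyphenyl)(hydroxy)methyl]oxolan-2-one F4. MsCl/Et3N followed by DBU eliminates it to the E-benzylidene lactone (3E,4S,5S)-5-({[tert-butyl(diphenyl)silyl]oxy}methyl)-4-(3,4-dimethoxyphenyl)-3-[(3,4-dimethoxyphenyl)methylidene]oxolan-2-one F5. n-Bu4NF/AcOH (THF) frees the alcohol (3E,4S,5S)-4-(3,4-dimethoxyphenyl)-3-[(3,4-dimethoxyphenyl)methylidene]-5-(hydroxymethyl)oxolan-2-one F6. TEMPO (cat.)/PhI(OAc)2 in MeCN–water oxidises it to (2S,3S,4E)-3-(3,4-dimethoxyphenyl)-4-[(3,4-dimethoxyphenyl)methylidene]-5-oxooxolane-2-carboxylic acid F7, and Me3SiCHN2 in MeOH/toluene gives 12.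

Second: step 5 (ether cleavage). The methyl ester or the lactone may be partly cleaved by BBr3, and the free catechols are air-sensitive. The fallback sets out from 12 and comes back at 14. The BBr3 reaction is run on to room temperature so that all four ethers and the ester are cleaved, giving (2S,3S,4E)-3-(3,4-dihydroxyphenyl)-4-[(3,4-dihydroxyphenyl)methylidene]-5-oxooxolane-2-carboxylic acid F8. Only the carboxylic acid is then re-esterified by Fischer esterification (MeOH, HCl generated from AcCl, rt), which leaves phenols untouched and the γ-lactone closed, to give 14.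

Third: step 3 (esterification). The α-hydroxy ester is a hindered, weak nucleophile, and the activated ynoic acid can be diverted to the N-acylurea or to DMAP adducts. The fallback sets out from 7 and comes back at 9. Compound 7 is acylated with propiolic acid (DCC, CH2Cl2, −20 °C) to methyl (2S)-3-(3,4-dimethoxyphenyl)-2-(prop-2-ynoyloxy)propanoate F1. The aryl group is then attached by Sonogashira coupling with 4-iodo-1,2-dimethoxybenzene (PdCl2(PPh3)2, CuI, K2CO3, THF, 50 °C) to give 9.

**Further compounds**
F1 | step 3 | methyl (2S)-3-(3,4-dimethoxyphenyl)-2-(prop-2-ynoyloxy)propanoate | COC(=O)[C@@H](OC(=O)C#C)Cc1ccc(OC)c(OC)c1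
F2 | step 4 | (5S)-5-({[tert-butyl(diphenyl)silyl]oxy}methyl)furan-2(5H)-one | CC(C)(C)[Si](OC[C@H]1OC(=O)C=C1)(c1ccccc1)c1ccccc1
F3 | step 4 | (4R,5S)-5-({[tert-butyl(diphenyl)silyl]oxy}methyl)-4-(3,4-dimethoxyphenyl)oxolan-2-one | CC(C)(C)[Si](OC[C@H]1OC(=O)C[C@@H]1c1ccc(OC)c(OC)c1)(c1ccccc1)c1ccccc1
F4 | step 4 | (4R,5S)-5-({[tert-butyl(diphenyl)silyl]oxy}methyl)-4-(3,4-dimethoxyphenyl)-3-[(3,4-dimethoxyphenyl)(hydroxy)methyl]oxolan-2-one (C3 and carbinol centres as formed) | CC(C)(C)[Si](OC[C@H]1OC(=O)C(C(O)c2ccc(OC)c(OC)c2)[C@@H]1c1ccc(OC)c(OC)c1)(c1ccccc1)c1ccccc1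
F5 | step 4 | (3E,4S,5S)-5-({[tert-butyl(diphenyl)silyl]oxy}methyl)-4-(3,4-dimethoxyphenyl)-3-[(3,4-dimethoxyphenyl)methylidene]oxolan-2-one | CC(C)(C)[Si](OC[C@H]1OC(=O)/C(=C/c2ccc(OC)c(OC)c2)[C@@H]1c1ccc(OC)c(OC)c1)(c1ccccc1)c1ccccc1
F6 | step 4 | (3E,4S,5S)-4-(3,4-dimethoxyphenyl)-3-[(3,4-dimethoxyphenyl)methylidene]-5-(hydroxymethyl)oxolan-2-one | OC[C@H]1OC(=O)/C(=C/c2ccc(OC)c(OC)c2)[C@@H]1c1ccc(OC)c(OC)c1
F7 | step 4 | (2S,3S,4E)-3-(3,4-dimethoxyphenyl)-4-[(3,4-dimethoxyphenyl)methylidene]-5-oxooxolane-2-carboxylic acid | OC(=O)[C@H]1OC(=O)/C(=C/c2ccc(OC)c(OC)c2)[C@@H]1c1ccc(OC)c(OC)c1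
F8 | step 5 | (2S,3S,4E)-3-(3,4-dihydroxyphenyl)-4-[(3,4-dihydroxyphenyl)methylidene]-5-oxooxolane-2-carboxylic acid | OC(=O)[C@H]1OC(=O)/C(=C/c2ccc(O)c(O)c2)[C@@H]1c1ccc(O)c(O)c1
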